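**Strategy.** The cage is cut at C5–C6 and C3–C11, the two bonds that tie the four-carbon bridge C6–C7–C10–C11 to the carbons flanking the C4 carbonyl of ring A, the acylphloroglucinol-derived triketone ring. The key step uses this C3–C4(=O)–C5 unit as a 1,3-dinucleophile. An aromatic acylphloroglucinol carrying a gem-dimethyl-tethered chloromethyl enone on C3 undergoes, in one operation, dearomative Michael addition (spiro-cyclopentane, C3–C11) and C-alkylation by the α-chloroketone (seven-membered ring, C5–C6) within a chiral ammonium ion pair. Isopropyl addition at C7, cation–enol closure of C1–C8 and bridgehead geranylation of C5 then complete the homoadamantane.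

Key step: step 4

Numbering used throughout: ring A = C1 (benzoyl-bearing), C2, C3 (spiro carbon), C4, C5 (geranyl-bearing), C9 (carbonyl between C5 and C1); C6 = CH2 on C5; C7 = methine; C8 = gem-dimethyl carbon on C1; C10 = CH2; C11 = cyclopentane methine on C3; C12 (gem-dimethyl), C13, C14 = remaining cyclopentane carbons.

Assumption: the cinchonidine-derived ammonium salt is taken to favour the enantiomer drawn; if the sense proves opposite, the pseudo-enantiomeric cinchonine-derived salt is used with no other change.

Compounds 1, 4, 7 and 14 are commercial.

**Step 1**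
Reactants: 1 2,2-dimethylpent-4-enal
Product: 3 2,2-dimethylbutanedial, via ozonide 2 (not isolated)
Conditions: O3, CH2Cl2, −78 °C; then Me2S, −78 °C to rt; used crude
Reagents that add atoms: ozone, [O-][O+]=O
Why: Ozonolysis with reductive work-up cleaves the terminal alkene to the CH2–CHO group while the neopentyl aldehyde survives at low temperature; no stereocenter is formed.

**Step 2**
Reactants: 3 2,2-dimethylbutanedial; 4 2,4,6-trihydroxybenzophenone (1.5 equiv)
Product: 6 4-(3-benzoyl-2,4,6-trihydroxyphenyl)-2,2-dimethylbutanal, via quinone methide 5 (not isolated)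
Conditions: L-proline (0.2 equiv), diethyl 2,6-dimethyl-1,4-dihydropyridine-3,5-dicarboxylate (1.2 equiv), CH2Cl2, rt
Reagents that add atoms: none
Why: Proline-catalysed Knoevenagel condensation of the unhindered CH2–CHO group with the free ring carbon gives the ortho-quinone methide, which the dihydropyridine reduces by conjugate hydride transfer (three-component reductive alkylation); the neopentyl aldehyde is too hindered to condense and no stereocenter is formed.

**Step 3**
Reactants: 6 aryl aldehyde; 7 1-chloro-3-(triphenyl-λ5-phosphanylidene)propan-2-one (1.5 equiv)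
Product: 8 (E)-7-(3-benzoyl-2,4,6-trihydroxyphenyl)-1-chloro-5,5-dimethylhept-3-en-2-one
Conditions: toluene, 90 °C
Reagents that add atoms: none
Why: Wittig olefination with the ketone-stabilised ylide, which is too weakly basic to deprotonate the phenols, should give the (E)-enone at the non-enolisable aldehyde.

**Step 4**
Reactants: 8 chloromethyl enone
Product: 10 tricyclic C7-ketone, via spiro dienone 9 (not isolated)
Conditions: N-(9-anthracenylmethyl)-O-allylcinchonidinium bromide (0.2 equiv), CsOH·H2O (4 equiv), CH2Cl2, 4 Å molecular sieves, 0.01 M, −50 to −20 °C; dilute HCl work-up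
Reagents that add atoms: none
Why: The phenoxide of 8, paired with the chiral ammonium cation, adds through its alkylated ring carbon C3 to the β-carbon C11 of the tethered enone with loss of aromaticity to give spiro dienone 9, whose free ring carbon C5 then displaces chloride from the α-chloroketone (Michael addition, then SN2 C-alkylation). The closest known reaction type is the phase-transfer alkylative dearomatization–annulation of acylphloroglucinols with bis-electrophiles, here run intramolecularly as a (3+4) annulation across C3–C4(=O)–C5. The cyclopentane closes 5-exo-trig, helped by the gem-dimethyl group on the tether, and the cycloheptanone closes 7-exo-tet, made feasible by the high SN2 reactivity of the α-chloroketone. C3 and C11 are formed in the reversible Michael step, so the irreversible ring closure should select the isomer in which the seven-membered ring forms on the side of C11 that carries H, away from the gem-dimethyl carbon C12; C5 follows from the bicyclic constraint and the absolute sense from the cinchona cation. The step needs C- over O-alkylation and attack by C5 and not by the benzoylated C1, which the soft α-chloroketone and the much higher nucleophilicity of the unacylated C5 should secure.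

**Step 5**
Reactants: 10 tricyclic C7-ketone
Product: 11 C7 isopropyl carbinol
Conditions: CeCl3 (anhydrous, 6 equiv), i-PrMgCl (6 equiv), THF, −78 to 0 °C; aq NH4Cl
Reagents that add atoms: isopropylmagnesium chloride, CC(C)[Mg]Cl
Why: Organocerium 1,2-addition (Grignard type) should occur at C7, the only unhindered ketone, because the benzoyl triketone is shielded as its enolate and C4 is flanked by C3 and C5; the new carbinol center forms as a mixture that step 6 erases.

**Step 6**
Reactants: 11 C7 isopropyl carbinol
Product: 13 des-geranyl cage trione, via alkene 12 (not isolated)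
Conditions: TfOH (0.5 equiv), (CF3)2CHOH/CH2Cl2 1:4, 0 °C to rt
Reagents that add atoms: none
Why: Acid ionises the tertiary carbinol and reversible proton loss and regain through the tetrasubstituted alkene 12 relays the cation to C8, which the enol carbon C1 captures irreversibly (cation–enol cyclisation closing the C1–C8 bond), while O-alkylated or eliminated isomers re-ionise; C1 and C7 are fixed by the cage because only the arrangement with C8 pointing at C1 can close.

**Step 7**
Reactants: 13 des-geranyl cage trione; 14 geranyl bromide (3 equiv)
Product: 16 target, via bridgehead organolithium 15 (not isolated)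
Conditions: lithium 2,2,6,6-tetramethylpiperidide (1.5 equiv), THF, −78 °C; then 14, −78 to 0 °C
Reagents that add atoms: none
Why: Deprotonation of the only acidic C–H left, the bridgehead C5–H between the C4 and C9 carbonyls, and SN2 alkylation of the bridgehead carbanion with the allylic bromide (bridgehead alkylation of a bicyclic triketone) should give the target with C5 fixed by the cage and the (E)-alkene of the geranyl unit unchanged.

**Compound list**

1 | 2,2-dimethylpent-4-enal | C=CCC(C)(C)C=O | starting material
2 | 3-(2,2-dimethyl-3-oxopropyl)-1,2,4-trioxolane (ozonide of 1) | O=CC(C)(C)CC1OCOO1 | intermediate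
3 | 2,2-dimethylbutanedial | O=CCC(C)(C)C=O | intermediate
4 | 2,4,6-trihydroxybenzophenone | O=C(c1ccccc1)c1c(O)cc(O)cc1O | starting material
5 | ortho-quinone methide from condensation of 4 at its ring carbon with the CH2–CHO group of 3 | O=CC(C)(C)CC=C1C(=O)C=C(O)C(C(=O)c2ccccc2)=C1O | intermediate
6 | 4-(3-benzoyl-2,4,6-trihydroxyphenyl)-2,2-dimethylbutanal | O=CC(C)(C)CCc1c(O)cc(O)c(C(=O)c2ccccc2)c1O | intermediate
7 | 1-chloro-3-(triphenyl-λ5-phosphanylidene)propan-2-one | O=C(CCl)C=P(c1ccccc1)(c1ccccc1)c1ccccc1 | starting material
8 | (E)-7-(3-benzoyl-2,4,6-trihydroxyphenyl)-1-chloro-5,5-dimethylhept-3-en-2-one | O=C(CCl)/C=C/C(C)(C)CCc1c(O)cc(O)c(C(=O)c2ccccc2)c1O | intermediate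
9 | spiro dienone: cyclohexadienone ring A spiro-fused at C3 to the 2,2-dimethylcyclopentane, C11 bearing the 3-chloro-2-oxopropyl arm; C3 and C11 as in 10 | O=C1C=C(O)C(C(=O)c2ccccc2)=C(O)[C@]13CCC(C)(C)[C@H]3CC(=O)CCl | intermediate
10 | tricyclic C7-ketone: C6H2–C7(=O)–C10H2–C11H bridge across C5 and C3 of ring A, cyclopentane fused at C3–C11, C5–H, C1-benzoyl with C1=C9 enol; C3, C5, C11 as in the target, C12 on the C2 side | O=C1[C@H]2CC(=O)C[C@@H]3C(C)(C)CC[C@@]13C(=O)C(C(=O)c4ccccc4)=C2O | intermediate
11 | C7 isopropyl carbinol of 10 (both C7 epimers) | O=C1[C@H]2CC(O)(C(C)C)C[C@@H]3C(C)(C)CC[C@@]13C(=O)C(C(=O)c4ccccc4)=C2O | intermediate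
12 | C7 isopropylidene alkene (C7=C8) | O=C1[C@H]2CC(=C(C)C)C[C@@H]3C(C)(C)CC[C@@]13C(=O)C(C(=O)c4ccccc4)=C2O | intermediate
13 | des-geranyl cage trione: the target with H in place of geranyl at C5, all other centers as in the target | O=C1[C@H]2C[C@H]3C[C@@H]4C(C)(C)CC[C@@]14C(=O)[C@@](C(=O)c5ccccc5)(C2=O)C3(C)C | intermediate
14 | geranyl bromide, (E)-1-bromo-3,7-dimethylocta-2,6-diene | CC(C)=CCC/C(C)=C/CBr | starting material
15 | C5 bridgehead organolithium of 13 | [Li][C@@]12C[C@H]3C[C@@H]4C(C)(C)CC[C@]4(C1=O)C(=O)[C@@](C(=O)c1ccccc1)(C2=O)C3(C)C | intermediate
16 | CNP0168637.1, the 5-geranyl homoadamantane trione | CC(C)=CCC/C(C)=C/C[C@@]12C[C@H]3C[C@@H]4C(C)(C)CC[C@]4(C1=O)C(=O)[C@@](C(=O)c1ccccc1)(C2=O)C3(C)C | target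

**Step count.** Total: 7 steps. Longest linear sequence: 7 steps (from 1).

**Steps most likely to fail and fallbacks**

Step 4. The chiral ion pair may discriminate the two faces poorly during spirocyclisation and ring closure, and hydroxide may divert the α-chloroketone into Favorskii or Darzens-type closure. The fallback sets out from 8 and runs the same annulation with Cs2CO3 in MeCN at high dilution, giving 10 as the racemate. The strongly acidic enol is then resolved by fractional crystallisation of its salt with 1-phenylethylamine (enantiomer chosen to crystallise 10 in the drawn configuration), the ammonium enolate salt F1. Breaking the salt with dilute HCl returns to the route at 10.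

Step 6. The tertiary cation may be lost through proton loss to endocyclic alkenes or O-alkylation of the enol faster than it is relayed to C8 and trapped at C1. The fallback sets out from 10. Wittig olefination with the ylide from isopropyltriphenylphosphonium iodide and n-BuLi gives the alkene 12 in isolated form. Selenium-induced carbocyclisation (PhSeCl, then SnCl4, CH2Cl2, −78 °C) lets C1 open the seleniranium ion at C8 and gives the C7 phenylselanyl cage F2. Radical deselenation (Bu3SnH, azobisisobutyronitrile, toluene, 80 °C) returns to the route at 13.

Step 7. The hindered bridgehead carbanion may react with the allylic bromide by electron transfer, SN2′ attack or elimination instead of direct substitution. The fallback sets out from 13. The carbanion is quenched with I2 to give the C5 bridgehead iodide F3. Reductive cross-electrophile allylation with commercial geranyl acetate (NiCl2(dme), 4,4′-di-tert-butyl-2,2′-bipyridine, Zn, MgCl2, N,N-dimethylacetamide, rt) should couple the bridgehead radical at the unhindered allyl terminus with retention of the (E)-alkene, and returns to the route at 16.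

**Further compounds**

F1 | step 4 | 1-phenylethylammonium enolate salt of 10 (the structure does not show the hand of the amine) | CC([NH3+])c1ccccc1.O=C1[C@H]2CC(=O)C[C@@H]3C(C)(C)CC[C@@]13C(=O)C(C(=O)c4ccccc4)=C2[O-]
F2 | step 6 | C7 phenylselanyl derivative of cage 13 | O=C1[C@H]2C[C@@]3([Se]c6ccccc6)C[C@@H]4C(C)(C)CC[C@@]14C(=O)[C@@](C(=O)c5ccccc5)(C2=O)C3(C)C
F3 | step 7 | C5 bridgehead iodide of cage 13 | I[C@@]12C[C@H]3C[C@@H]4C(C)(C)CC[C@]4(C1=O)C(=O)[C@@](C(=O)c1ccccc1)(C2=O)C3(C)C
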